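The 1,2-dioxane ring (O1–O2–C3–C4–C5–C6) is read as a cyclobutane that has taken up dioxygen. C3 and C6 are 1,4-related carbons held together by C4–C5 and by the O1–O2 bridge, so excising both oxygens rejoins them as a ring bond. Forward, cobalt-catalysed aerobic oxidation of a tertiary cyclobutanol severs this strained bond and inserts dioxygen, creating the ring, two C–O bonds and both stereocentres at once. The precursor carries the silyl-capped pentynyl chain on the carbinol carbon and a silyloxyethyl arm on the adjacent ring carbon. Ketalisation, arm oxidation, enzymatic resolution and Sonogashira coupling finish the synthesis.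

Key step: step 4

Structure check: the target is (3S,6R). The C6 methoxy group and the C3 acetate arm are cis (OMe axial, both carbon chains equatorial), and the side chain is CH2=CH(CH2)7–CH=CH(E)–C≡C–(CH2)3–.
Enzyme: the lipase is chosen to hydrolyse the (3R,6S)-ester faster, so the wanted (3S,6R)-ester is the one that remains.
Conventions: all dioxanes are numbered O1–O2–C3–C4–C5–C6 (C3 bears the two-carbon arm, C6 the oxygen substituent and the pentynyl chain). Racemates 11–16 are drawn as the enantiomer that leads to the target.
Design remarks:
- The arm stays at the alcohol oxidation level, because an ester arm would lactonise onto the tertiary alcohol and block alkoxy radical formation.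
- TBS is chosen because it is lost anyway in the acidic methanol of step 5.
- The alkyne is freed in that same flask, before the base-sensitive β-peroxy ester exists.

Step 1
Reactants: 1 cyclobutanone
Product: 2 cyclobutanone N,N-dimethylhydrazone
Conditions: Me2NNH2 (1.2 equiv), 4 Å MS, CH2Cl2, 0 °C → rt
Reagents that add atoms: N,N-dimethylhydrazine, CN(C)N
Why: Hydrazone formation (carbonyl condensation) is fast on the strained, highly electrophilic ketone and is pulled to completion by removal of water.

Step 2
Reactants: 2 cyclobutanone N,N-dimethylhydrazone; 3 (2-bromoethoxy)(tert-butyl)dimethylsilane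
Product: 6 2-[2-(tert-butyldimethylsilyloxy)ethyl]cyclobutan-1-one (racemic), via lithium azaenolate 4 (not isolated), via alkylated hydrazone 5 (not isolated)
Conditions: LiN(iPr)2 (LDA), THF, −78 → 0 °C; 3, −78 °C → rt; then sat. aq oxalic acid, Et2O, rt
Reagents that add atoms: water, O
Why: Azaenolate (metallated hydrazone) alkylation should give clean SN2 monoalkylation with the primary bromide where the free ketone enolate would self-condense, the mild biphasic C=N hydrolysis spares the silyl ether, and the new ring stereocentre may be racemic because step 4 erases it.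

Step 3
Reactants: 6 2-[2-(tert-butyldimethylsilyloxy)ethyl]cyclobutan-1-one; 7 (5-chloropent-1-yn-1-yl)trimethylsilane
Product: 9 1-[5-(trimethylsilyl)pent-4-yn-1-yl]-2-[2-(tert-butyldimethylsilyloxy)ethyl]cyclobutan-1-ol (racemic mixture of diastereomers), via Grignard reagent 8 (not isolated)
Conditions: 7, Mg, I2 (crystal), THF, reflux; then 6, THF, −78 → 0 °C; sat. aq NH4Cl
Reagents that add atoms: none
Why: Grignard 1,2-addition to a cyclobutanone relieves angle strain on rehybridisation and so outruns enolisation, the silyl cap removes the acidic alkyne proton, and the diastereomer mixture is used as such because neither centre survives step 4.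

Step 4
Reactants: 9 1-[5-(trimethylsilyl)pent-4-yn-1-yl]-2-[2-(tert-butyldimethylsilyloxy)ethyl]cyclobutan-1-ol
Product: 11 rac-(3S,6R)-3-[2-(tert-butyldimethylsilyloxy)ethyl]-6-[5-(trimethylsilyl)pent-4-yn-1-yl]-1,2-dioxan-6-ol, via hydroperoxy ketone 10 (not isolated)
Conditions: Co(acac)2 (10–20 mol %), O2 (1 atm), ClCH2CH2Cl, 40 °C
Reagents that add atoms: dioxygen, O=O
Why: Co(acac)2 is oxidised by O2 to a trivalent cobalt species that binds the tertiary alcohol as its alkoxide, Co–O homolysis releases the cyclobutyloxy radical, strain-driven β-scission cuts the C6–C3 bond to give the C6 ketone and a secondary C3 radical, O2 adds to C3 at close to the diffusion limit, and the peroxyl radical is picked up by divalent cobalt and protonated by the next molecule of 9, which gives hydroperoxide 10 and restarts the cycle without an external reductant. The closest known reaction type is this very one, the cobalt-catalysed aerobic ring expansion of cyclobutanols to 1,2-dioxan-3-ols, the homologue of the manganese-catalysed cyclopropanol-to-dioxolanol oxidation. The single ring closes by 6-exo-trig addition of the terminal hydroperoxide oxygen (O1) to the C6 carbonyl carbon. C3 arises from a planar radical with no controlling element and is racemic, whereas C6 is a hemiketal centre that equilibrates by ring–chain tautomerism and should settle, under the anomeric effect, with OH axial and both carbon substituents equatorial (3S*,6R*). The selectivity needed is cleavage toward the substituted ring carbon, which the arm on that carbon secures (secondary versus primary radical), while loss of the exocyclic chain releases no strain and 1,5-hydrogen transfer from the propargylic CH2 cannot compete with opening of the four-membered ring. No hydride source is present, so the capped alkyne is not hydrofunctionalised, the silyl ether is inert, and both diastereomers of 9 converge on 11.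

Step 5
Reactants: 11 rac-(3S,6R)-3-[2-(tert-butyldimethylsilyloxy)ethyl]-6-[5-(trimethylsilyl)pent-4-yn-1-yl]-1,2-dioxan-6-ol
Product: 13 rac-2-[(3S,6R)-6-methoxy-6-(pent-4-yn-1-yl)-1,2-dioxan-3-yl]ethanol, via silylalkyne alcohol 12 (not isolated)
Conditions: TsOH·H2O (10 mol %), MeOH, rt; then K2CO3 (excess), same flask, rt
Reagents that add atoms: methanol, CO
Why: Acid-catalysed ketal exchange through the peroxycarbenium ion is under thermodynamic control, so the anomeric effect places OMe axial and cis to the equatorial C3 arm (3S*,6R*), the same acid methanolyses the primary TBS ether, and the following carbonate-mediated protiodesilylation frees the alkyne while no β-peroxy ester is present.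

Step 6
Reactants: 13 rac-2-[(3S,6R)-6-methoxy-6-(pent-4-yn-1-yl)-1,2-dioxan-3-yl]ethanol
Product: 15 rac-2-[(3S,6R)-6-methoxy-6-(pent-4-yn-1-yl)-1,2-dioxan-3-yl]acetic acid, via aldehyde 14 (not isolated)
Conditions: TEMPO (20 mol %), PhI(OAc)2 (2.5 equiv), MeCN–pH 7 buffer (NaH2PO4/Na2HPO4) 1:1, 0 °C → rt
Reagents that add atoms: water, O
Why: Oxoammonium (TEMPO) oxidation takes the primary alcohol through the aldehyde hydrate to the acid under metal-free, buffered conditions that should leave the O–O bond, the ketal, the terminal alkyne and both stereocentres untouched.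

Step 7
Reactants: 15 rac-2-[(3S,6R)-6-methoxy-6-(pent-4-yn-1-yl)-1,2-dioxan-3-yl]acetic acid
Product: 16 methyl rac-2-[(3S,6R)-6-methoxy-6-(pent-4-yn-1-yl)-1,2-dioxan-3-yl]acetate
Conditions: TMSCHN2, toluene–MeOH 4:1, 0 °C
Reagents that add atoms: (trimethylsilyl)diazomethane, C[Si](C)(C)C=[N+]=[N-]
Why: O-Methylation of a carboxylic acid by a diazoalkane starts with proton transfer from the acid and needs no base, which avoids β-elimination of the peroxide from the new ester.

Step 8
Reactants: 16 methyl rac-2-[(3S,6R)-6-methoxy-6-(pent-4-yn-1-yl)-1,2-dioxan-3-yl]acetate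
Product: 17 methyl 2-[(3S,6R)-6-methoxy-6-(pent-4-yn-1-yl)-1,2-dioxan-3-yl]acetate (single enantiomer)
Conditions: a lipase from a commercial panel (one that leaves 17 unreacted), pH 7 buffer (NaH2PO4/Na2HPO4)–MTBE, 30 °C, stopped just past half conversion; acid removed with aq NaHCO3
Reagents that add atoms: none
Why: Enzymatic kinetic resolution by enantioselective ester hydrolysis works at neutral pH that the peroxide tolerates, running it past half conversion trades material for enantiopurity of the unreacted ester, and selecting C3 fixes C6 as well because the two centres are already locked relative to each other.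

Step 9
Reactants: 18 9-decen-1-ol
Product: 19 9-decenal
Conditions: TEMPO (10 mol %), PhI(OAc)2 (1.1 equiv), CH2Cl2, rt
Reagents that add atoms: none
Why: Oxoammonium (TEMPO) oxidation in a water-free medium stops at the aldehyde and ignores the terminal alkene.

Step 10
Reactants: 19 9-decenal
Product: 20 (1E)-1-iodoundeca-1,10-diene
Conditions: CrCl2 (6 equiv), CHI3 (2 equiv), 1,4-dioxane–THF 6:1, 0 °C → rt
Reagents that add atoms: iodoform, IC(I)I
Why: Takai olefination adds the geminal dichromium reagent to the aldehyde and eliminates from the less crowded adduct to give the E-vinyl iodide, the dioxane-rich medium reinforcing the E preference and the remote alkene being inert.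

Step 11
Reactants: 17 methyl 2-[(3S,6R)-6-methoxy-6-(pent-4-yn-1-yl)-1,2-dioxan-3-yl]acetate; 20 (1E)-1-iodoundeca-1,10-diene
Product: 21 target
Conditions: PdCl2(PPh3)2 (5 mol %), CuI (10 mol %), Et3N (3 equiv), THF (degassed), rt
Reagents that add atoms: none
Why: Sonogashira coupling of a vinyl iodide proceeds at room temperature with retention of the E geometry, hindered dialkyl peroxides and peroxyketals are known to tolerate such palladium/copper couplings, and the short exposure to a limited amount of amine leaves C3 and C6 unchanged.

Compound list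
1 | cyclobutanone | O=C1CCC1 | starting material
2 | cyclobutanone N,N-dimethylhydrazone | CN(C)N=C1CCC1 | intermediate
3 | (2-bromoethoxy)(tert-butyl)dimethylsilane | CC(C)(C)[Si](C)(C)OCCBr | starting material
4 | lithium azaenolate of 2 (not isolated) | [Li+].CN(C)[N-]C1=CCC1 | intermediate
5 | 2-[2-(tert-butyldimethylsilyloxy)ethyl]cyclobutanone N,N-dimethylhydrazone (racemic, not isolated) | CN(C)N=C1CCC1CCO[Si](C)(C)C(C)(C)C | intermediate
6 | 2-[2-(tert-butyldimethylsilyloxy)ethyl]cyclobutan-1-one (racemic) | O=C1CCC1CCO[Si](C)(C)C(C)(C)C | intermediate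
7 | (5-chloropent-1-yn-1-yl)trimethylsilane | C[Si](C)(C)C#CCCCCl | starting material
8 | [5-(trimethylsilyl)pent-4-yn-1-yl]magnesium chloride (not isolated) | C[Si](C)(C)C#CCCC[Mg]Cl | intermediate
9 | 1-[5-(trimethylsilyl)pent-4-yn-1-yl]-2-[2-(tert-butyldimethylsilyloxy)ethyl]cyclobutan-1-ol (racemic, diastereomer mixture) | C[Si](C)(C)C#CCCCC1(O)CCC1CCO[Si](C)(C)C(C)(C)C | intermediate
10 | 11-(tert-butyldimethylsilyloxy)-9-hydroperoxy-1-(trimethylsilyl)undec-1-yn-6-one (racemic, not isolated) | C[Si](C)(C)C#CCCCC(=O)CCC(OO)CCO[Si](C)(C)C(C)(C)C | intermediate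
11 | rac-(3S,6R)-3-[2-(tert-butyldimethylsilyloxy)ethyl]-6-[5-(trimethylsilyl)pent-4-yn-1-yl]-1,2-dioxan-6-ol (a 1,2-dioxan-3-ol in systematic numbering) | C[Si](C)(C)C#CCCC[C@]1(O)CC[C@@H](CCO[Si](C)(C)C(C)(C)C)OO1 | intermediate
12 | rac-2-{(3S,6R)-6-methoxy-6-[5-(trimethylsilyl)pent-4-yn-1-yl]-1,2-dioxan-3-yl}ethanol (not isolated) | C[Si](C)(C)C#CCCC[C@]1(OC)CC[C@@H](CCO)OO1 | intermediate
13 | rac-2-[(3S,6R)-6-methoxy-6-(pent-4-yn-1-yl)-1,2-dioxan-3-yl]ethanol | C#CCCC[C@]1(OC)CC[C@@H](CCO)OO1 | intermediate
14 | rac-2-[(3S,6R)-6-methoxy-6-(pent-4-yn-1-yl)-1,2-dioxan-3-yl]acetaldehyde (not isolated) | C#CCCC[C@]1(OC)CC[C@@H](CC=O)OO1 | intermediate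
15 | rac-2-[(3S,6R)-6-methoxy-6-(pent-4-yn-1-yl)-1,2-dioxan-3-yl]acetic acid | C#CCCC[C@]1(OC)CC[C@@H](CC(=O)O)OO1 | intermediate
16 | methyl rac-2-[(3S,6R)-6-methoxy-6-(pent-4-yn-1-yl)-1,2-dioxan-3-yl]acetate (racemate, drawn as the wanted enantiomer) | C#CCCC[C@]1(OC)CC[C@@H](CC(=O)OC)OO1 | intermediate
17 | methyl 2-[(3S,6R)-6-methoxy-6-(pent-4-yn-1-yl)-1,2-dioxan-3-yl]acetate (single enantiomer) | C#CCCC[C@]1(OC)CC[C@@H](CC(=O)OC)OO1 | intermediate
18 | 9-decen-1-ol | C=CCCCCCCCCO | starting material
19 | 9-decenal | C=CCCCCCCCC=O | intermediate
20 | (1E)-1-iodoundeca-1,10-diene | C=CCCCCCCC/C=C/I | intermediate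
21 | methyl 2-{(3S,6R)-6-[(6E)-hexadeca-6,15-dien-4-yn-1-yl]-6-methoxy-1,2-dioxan-3-yl}acetate | C=CCCCCCCC/C=C/C#CCCC[C@]1(OC)CC[C@@H](CC(=O)OC)OO1 | target

Total step count: 11. Longest linear sequence: 9 (steps 1–8 and 11).

Steps most likely to fail

Step 4. Three things may go wrong: the cobalt alkoxide may form slowly from the hindered tertiary alcohol, part of the scission may run toward the unsubstituted ring CH2, or cobalt may decompose the hydroperoxide before it cyclises. The fallback builds the same ring by ionic chemistry. It sets out from Grignard reagent 8 and returns at racemic ester 16.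
- Reagent 8 is acylated with N-methoxy-N-methylpent-4-enamide to give 10-(trimethylsilyl)dec-1-en-9-yn-5-one F1.
- Cross-metathesis with methyl acrylate (second-generation Hoveyda–Grubbs catalyst, CH2Cl2, 40 °C) gives methyl (2E)-6-oxo-11-(trimethylsilyl)undec-2-en-10-ynoate F2.
- Urea–hydrogen peroxide with catalytic Sc(OTf)3 in MeOH converts the ketone into methyl (2E)-6-hydroperoxy-6-methoxy-11-(trimethylsilyl)undec-2-en-10-ynoate F3.
- Catalytic Et2NH in CF3CH2OH closes the ring by intramolecular conjugate addition of the hydroperoxide to the enoate, giving methyl rac-2-{(3S,6R)-6-methoxy-6-[5-(trimethylsilyl)pent-4-yn-1-yl]-1,2-dioxan-3-yl}acetate F4.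
- AgNO3-catalysed protiodesilylation in aqueous acetone then gives 16.

Step 8. The enzyme may discriminate poorly between the antipodes, because the stereocentre lies β to the reacting carbonyl group. The fallback replaces kinetic resolution by physical separation. Racemic 16 is resolved by preparative supercritical-fluid chromatography on a polysaccharide-based chiral stationary phase. It sets out from 16 and returns at 17, and no new compound arises on this path (entry F0). The enantiomer to carry on is identified by taking a sample through step 11 and comparing the sign of rotation with that of the natural product.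

Step 11. The amine may induce β-elimination of the peroxide from the ester with ring opening. Phosphine, monovalent copper or zerovalent palladium may reduce the O–O bond, and the alkyne may dimerise oxidatively. The fallback is a Stille coupling free of base, copper and phosphine. It sets out from 17 and returns at 21. Ester 17 is warmed with Bu3SnOMe (toluene, 60 °C, MeOH removed) to give methyl 2-{(3S,6R)-6-methoxy-6-[5-(tributylstannyl)pent-4-yn-1-yl]-1,2-dioxan-3-yl}acetate F5. F5 is then coupled with 20 under PdCl2(MeCN)2 in DMF at rt.

Further compounds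
F1 | step 4 | 10-(trimethylsilyl)dec-1-en-9-yn-5-one | C[Si](C)(C)C#CCCCC(=O)CCC=C
F2 | step 4 | methyl (2E)-6-oxo-11-(trimethylsilyl)undec-2-en-10-ynoate | COC(=O)/C=C/CCC(=O)CCCC#C[Si](C)(C)C
F3 | step 4 | methyl (2E)-6-hydroperoxy-6-methoxy-11-(trimethylsilyl)undec-2-en-10-ynoate (racemic) | COC(=O)/C=C/CCC(OC)(OO)CCCC#C[Si](C)(C)C
F4 | step 4 | methyl rac-2-{(3S,6R)-6-methoxy-6-[5-(trimethylsilyl)pent-4-yn-1-yl]-1,2-dioxan-3-yl}acetate | C[Si](C)(C)C#CCCC[C@]1(OC)CC[C@@H](CC(=O)OC)OO1
F0 | step 8 | none | none
F5 | step 11 | methyl 2-{(3S,6R)-6-methoxy-6-[5-(tributylstannyl)pent-4-yn-1-yl]-1,2-dioxan-3-yl}acetate | CCCC[Sn](CCCC)(CCCC)C#CCCC[C@]1(OC)CC[C@@H](CC(=O)OC)OO1
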